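**Retrosynthetic overview**

- The strategy rests on the (Z)-5-ylidene-4-methylbutenolide: ring O1'–C2'–C3'–C4'–C5' with the exocyclic C5'=C15 alkene conjugated to the E C13=C14 alkene. This ring is the 5-exo-dig lactonisation product of a (Z)-3-methylpent-2-en-4-ynoic acid, so C4'–C5' and O1'–C5' are cut together, giving a triol (E)-enyne and (Z)-3-iodobut-2-enoic acid.
- The butenolide is the only ring built, and it is built last. The decalin (rings A/B) with C5, C6, C9 and C10 is taken intact from larixol.
- The enyne comes from the C15 enal by one-carbon homologation; the enal comes from a 6α,8α,15,18-tetraol, released in one hydride reduction of an epoxy nitrato enoate.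
- C18–O is made from the 6α-nitrite (1,5-hydrogen transfer, oxygen trapping). C8–O comes from α-face epoxidation of the 8(17)-alkene. C13=C14 comes from olefination of the methyl ketone obtained by degrading the larixol side chain.

Key step: step 10

Remark: the target is read as a normal-series labdane (5α-H, 9α-H, 10β-CH3) with 6α-OH, 8α-OH/8β-CH3 and the 4α-CH2OH (C18). Labdane numbering is used, with C15 as the ylidene carbon and primed locants for the butenolide. Larixol is taken as purchasable.

**Route**

Step 1
Reactants: 1 larixol, (13S)-labda-8(17),14-diene-6α,13-diol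
Product: 2 6α-hydroxy-14,15-dinorlabd-8(17)-en-13-one
Conditions: KMnO4, BnEt3NCl, CH2Cl2, 0 °C to rt
Reagents that add atoms: none
Why: Permanganate cleaves the monosubstituted vinyl group of the tertiary allylic carbinol and degrades the side chain to the C13 methyl ketone (loss of C14 and C15, the ketone oxygen being the former 13-OH), while the hindered 8(17)-methylene and the secondary 6α-OH should react more slowly under cold phase-transfer conditions; no decalin stereocentre is touched.

Step 2
Reactants: 2 6α-hydroxy-14,15-dinorlabd-8(17)-en-13-one; 3 triethyl phosphonoacetate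
Product: 4 ethyl (13E)-6α-hydroxylabda-8(17),13-dien-15-oate
Conditions: NaH (excess), THF, 0 °C to 50 °C; chromatography
Reagents that add atoms: none
Why: Horner–Wadsworth–Emmons olefination of the methyl ketone with excess phosphonate anion (the 6-alkoxide is a spectator) should give the β,β-disubstituted enoate with the 13E isomer (ester trans to the larger C12 chain) predominating, the minor 13Z isomer being removed by chromatography.

Step 3
Reactants: 4 ethyl (13E)-6α-hydroxylabda-8(17),13-dien-15-oate
Product: 5 ethyl (13E)-8α,17-epoxy-6α-hydroxylabd-13-en-15-oate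
Conditions: mCPBA, NaHCO3, CH2Cl2, 0 °C
Reagents that add atoms: mCPBA, O=C(OO)c1cccc(Cl)c1
Why: Prilezhaev epoxidation is chemoselective for the electron-rich 1,1-disubstituted 8(17)-alkene over the enoate and should occur mainly on the α-face, away from the axial 10β-methyl and the β-oriented C9 side chain, placing oxygen α and C17 β at C8 (any 8β,17-epoxide is separated).

Step 4
Reactants: 5 ethyl (13E)-8α,17-epoxy-6α-hydroxylabd-13-en-15-oate
Product: 6 ethyl (13E)-8α,17-epoxy-6α-(nitrosooxy)labd-13-en-15-oate
Conditions: NOCl, pyridine, −20 °C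
Reagents that add atoms: nitrosyl chloride, O=NCl
Why: O-Nitrosation of the only free hydroxyl by nitrosyl chloride in pyridine is fast at low temperature, the buffered medium should spare the epoxide and the enoate, and C6 keeps its configuration because the C6–O bond is not broken.

Step 5
Reactants: 6 ethyl (13E)-8α,17-epoxy-6α-(nitrosooxy)labd-13-en-15-oate
Product: 7 ethyl (13E)-8α,17-epoxy-6α-hydroxy-18-(nitrooxy)labd-13-en-15-oate
Conditions: hν (365 nm), O2 (bubbling), PhH, 10 °C
Reagents that add atoms: dioxygen, O=O
Why: Barton nitrite photolysis in its oxygen-trapping variant: O–NO homolysis gives the 6α-alkoxyl radical, whose equatorial oxygen lies peri to the equatorial 4α-methyl and abstracts a C18 hydrogen through a six-membered transition state (the axial 4β-methyl and C20 are out of reach), the C18 radical is captured by O2 and the peroxyl radical combines with NO and rearranges to the nitrate ester, so C4 becomes a stereocentre with the oxidised carbon α.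

Step 6
Reactants: 7 ethyl (13E)-8α,17-epoxy-6α-hydroxy-18-(nitrooxy)labd-13-en-15-oate
Product: 8 (13E)-labd-13-ene-6α,8α,15,18-tetraol
Conditions: LiAlH4, THF, 0 °C to 40 °C; Rochelle salt work-up
Reagents that add atoms: none
Why: Lithium aluminium hydride should do three reductions in one operation: hydride opening of the spiro-epoxide at the unhindered C17 methylene (giving the 8α-OH/8β-CH3 carbinol with the C8–O bond and its configuration intact), cleavage of the nitrate ester to the 18-alcohol, and 1,2-reduction of the β,β-disubstituted enoate to the allylic alcohol.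

Step 7
Reactants: 8 (13E)-labd-13-ene-6α,8α,15,18-tetraol
Product: 9 (13E)-6α,8α,18-trihydroxylabd-13-en-15-al
Conditions: activated MnO2, acetone, rt
Reagents that add atoms: none
Why: Manganese dioxide oxidises only the allylic C15 alcohol, leaving the neopentyl 18-OH, the secondary 6α-OH and the tertiary 8α-OH untouched, and should keep the 13E geometry.

Step 8
Reactants: 9 (13E)-6α,8α,18-trihydroxylabd-13-en-15-al; 10 dimethyl (1-diazo-2-oxopropyl)phosphonate
Product: 11 decalin triol (E)-enyne (C9 side chain CH2CH2–C(CH3)=CH–C≡CH, 13E; 6α-OH, 8α-OH/8β-CH3, 4α-CH2OH)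
Conditions: K2CO3, MeOH, 0 °C to rt
Reagents that add atoms: none
Why: Ohira–Bestmann (Seyferth–Gilbert) homologation: methanolysis of the reagent releases the diazomethylphosphonate anion, which olefinates the aldehyde and, after loss of N2 and 1,2-hydrogen shift, leaves the terminal alkyne; the mild carbonate/methanol medium tolerates the free triol and the β,β-disubstitution of the enal should disfavour conjugate addition of methanol.

Step 9
Reactants: 12 but-2-ynoic acid
Product: 13 (Z)-3-iodobut-2-enoic acid
Conditions: NaI, AcOH, 110 °C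
Reagents that add atoms: sodium iodide, [Na+].[I-]
Why: Hydroiodination of the ynoic acid by conjugate addition of iodide and anti protonation gives the (Z)-3-iodoalkenoic acid with iodine cis to the carboxyl group.

Step 10
Reactants: 11 decalin triol (E)-enyne; 13 (Z)-3-iodobut-2-enoic acid
Product: 15 CNP0126806.1 (target), via Z-enynoic acid 14 (not isolated)
Conditions: Pd(PPh3)4 (5 mol%), CuI (10 mol%), Et3N, degassed MeCN, rt, dark
Reagents that add atoms: none
Why: Oxidative addition of the Z-iodoacid (as its ammonium carboxylate) to Pd(0), transmetalation from the copper acetylide of 11 and reductive elimination form C4'–C5' and give the (Z)-2-en-4-ynoic acid 14 with the alkene geometry retained. The carboxylate, held cis to the alkyne, then adds anti across the metal-coordinated triple bond at the proximal carbon C5', and protodemetalation of the vinyl–metal species releases the butenolide ring O1'–C2'–C3'–C4'–C5', a 5-exo-dig closure forming O1'–C5'. The closest known reaction type is the Pd/Cu-catalysed tandem cross-coupling–lactonisation of (Z)-3-iodoalk-2-enoic acids with terminal alkynes to (Z)-γ-ylidenebutenolides. No stereocentre is created; the only new stereo-element is the C5'=C15 geometry, which should be Z (O1' cis to C14) because oxygen and metal add anti and the metal is replaced by hydrogen with retention. The step needs 5-exo over 6-endo (2-pyranone) closure, which the cis carboxylate/alkyne geometry and soft-metal activation favour, and it must leave the 13E alkene and the free 6α,8α,18-triol untouched, which the neutral room-temperature conditions allow.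

**Compound list**

1 | larixol, (13S)-labda-8(17),14-diene-6α,13-diol | C=C[C@@](C)(O)CC[C@@H]1[C@@]2(C)CCCC(C)(C)[C@@H]2[C@@H](O)CC1=C | starting material
2 | 6α-hydroxy-14,15-dinorlabd-8(17)-en-13-one | CC(=O)CC[C@@H]1[C@@]2(C)CCCC(C)(C)[C@@H]2[C@@H](O)CC1=C | intermediate
3 | triethyl phosphonoacetate | CCOC(=O)CP(=O)(OCC)OCC | starting material
4 | ethyl (13E)-6α-hydroxylabda-8(17),13-dien-15-oate | CCOC(=O)/C=C(\C)CC[C@@H]1[C@@]2(C)CCCC(C)(C)[C@@H]2[C@@H](O)CC1=C | intermediate
5 | ethyl (13E)-8α,17-epoxy-6α-hydroxylabd-13-en-15-oate | CCOC(=O)/C=C(\C)CC[C@@H]1[C@@]2(C)CCCC(C)(C)[C@@H]2[C@@H](O)C[C@]13CO3 | intermediate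
6 | ethyl (13E)-8α,17-epoxy-6α-(nitrosooxy)labd-13-en-15-oate | CCOC(=O)/C=C(\C)CC[C@@H]1[C@@]2(C)CCCC(C)(C)[C@@H]2[C@@H](ON=O)C[C@]13CO3 | intermediate
7 | ethyl (13E)-8α,17-epoxy-6α-hydroxy-18-(nitrooxy)labd-13-en-15-oate | CCOC(=O)/C=C(\C)CC[C@@H]1[C@@]2(C)CCC[C@@](C)(CO[N+](=O)[O-])[C@@H]2[C@@H](O)C[C@]13CO3 | intermediate
8 | (13E)-labd-13-ene-6α,8α,15,18-tetraol | OC/C=C(\C)CC[C@@H]1[C@@]2(C)CCC[C@@](C)(CO)[C@@H]2[C@@H](O)C[C@@]1(C)O | intermediate
9 | (13E)-6α,8α,18-trihydroxylabd-13-en-15-al | O=C/C=C(\C)CC[C@@H]1[C@@]2(C)CCC[C@@](C)(CO)[C@@H]2[C@@H](O)C[C@@]1(C)O | intermediate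
10 | dimethyl (1-diazo-2-oxopropyl)phosphonate | COP(=O)(OC)C(=[N+]=[N-])C(C)=O | starting material
11 | decalin triol (E)-enyne | C#C/C=C(\C)CC[C@@H]1[C@@]2(C)CCC[C@@](C)(CO)[C@@H]2[C@@H](O)C[C@@]1(C)O | intermediate
12 | but-2-ynoic acid | CC#CC(=O)O | starting material
13 | (Z)-3-iodobut-2-enoic acid | C/C(I)=C/C(=O)O | intermediate
14 | Z-enynoic acid (2Z,6E; Sonogashira product before lactonisation) | C/C(C#C/C=C(\C)CC[C@@H]1[C@@]2(C)CCC[C@@](C)(CO)[C@@H]2[C@@H](O)C[C@@]1(C)O)=C/C(=O)O | intermediate
15 | CNP0126806.1 | CC1=CC(=O)O/C1=C\C=C(/C)CC[C@@H]1[C@@]2(C)CCC[C@@](C)(CO)[C@@H]2[C@@H](O)C[C@@]1(C)O | target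

**Step count**

Total: 10 steps. Longest linear sequence: 9 steps (steps 1–8 and 10, from larixol); step 9 is a one-step side branch.

**Steps most likely to fail**

1. Step 5 (C18 oxygenation). The 6α-alkoxyl radical may fragment (C5–C6 β-scission) in competition with the 1,5-hydrogen transfer. Oxygen capture of the C18 radical may also be incomplete, leading to C-nitroso and oxime by-products, and the spiro-epoxide may not survive the radical medium. The fallback leaves the nitrite/oxygen manifold and closes the C18–O bond as a cyclic ether on an alkene-free intermediate; it sets out from 2 and returns at 8. Ketone 2 is epoxidised (mCPBA, NaHCO3, CH2Cl2) to 8α,17-epoxy-6α-hydroxy-14,15-dinorlabdan-13-one F1. A Suárez hypoiodite reaction (PhI(OAc)2, I2, hν, cyclohexane) then transfers iodine to C18 after the same 1,5-hydrogen shift and closes 8α,17:6α,18-diepoxy-14,15-dinorlabdan-13-one F2. Buffered RuCl3/NaIO4 oxidises the ether methylene to 8α,17-epoxy-13-oxo-14,15-dinorlabdan-18,6α-olide F3. Horner–Wadsworth–Emmons olefination with 3 gives ethyl (13E)-8α,17-epoxy-18,6α-olide-labd-13-en-15-oate F4. LiAlH4 then reduces lactone, epoxide and ester together to tetraol 8.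

2. Step 10 (key step). The closure may go partly 6-endo-dig to the 2-pyranone, the enyne may homocouple oxidatively, or the sequence may stall at the open acid. The fallback separates coupling from ring closure; it sets out from 11 and 13 and returns at 15. Acid 13 is esterified (MeI, K2CO3, DMF) to methyl (Z)-3-iodobut-2-enoate F5. Sonogashira coupling of F5 with 11 (PdCl2(PPh3)2, CuI, Et3N, THF) gives the methyl Z-enynoate F6, which cannot cyclise. Saponification (LiOH, THF/H2O) gives acid 14, now isolated, and silver(I) catalysis (AgNO3, acetone, dark) effects the 5-exo-dig lactonisation to 15.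

3. Step 8 (alkynylation of the enal). Methanol or methoxide may add in conjugate fashion during the homologation, and the base may scramble the 13E geometry through the dienolate. The fallback avoids the methanolic base by a Corey–Fuchs sequence on a silylated enal; it sets out from 9 and returns at 11. Enal 9 is silylated (TESCl, imidazole, DMAP, DMF) to the 6α,18-bis(triethylsilyl) ether enal F7. Dibromo-olefination (CBr4, PPh3, Et3N, CH2Cl2, 0 °C) gives the 1,1-dibromodiene F8. n-BuLi (excess, THF, −78 °C) then gives the bis(triethylsilyl) enyne F9, and TBAF (THF) releases triol enyne 11.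

**Further compounds**

F1 | step 5 | 8α,17-epoxy-6α-hydroxy-14,15-dinorlabdan-13-one | CC(=O)CC[C@@H]1[C@@]2(C)CCCC(C)(C)[C@@H]2[C@@H](O)C[C@]13CO3
F2 | step 5 | 8α,17:6α,18-diepoxy-14,15-dinorlabdan-13-one | CC(=O)CC[C@@H]1[C@@]2(C)CCC[C@@](C)(CO4)[C@@H]2[C@@H]4C[C@]13CO3
F3 | step 5 | 8α,17-epoxy-13-oxo-14,15-dinorlabdan-18,6α-olide | CC(=O)CC[C@@H]1[C@@]2(C)CCC[C@@](C)(C(=O)O4)[C@@H]2[C@@H]4C[C@]13CO3
F4 | step 5 | ethyl (13E)-8α,17-epoxy-18,6α-olide-labd-13-en-15-oate | CCOC(=O)/C=C(\C)CC[C@@H]1[C@@]2(C)CCC[C@@](C)(C(=O)O4)[C@@H]2[C@@H]4C[C@]13CO3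
F5 | step 10 | methyl (Z)-3-iodobut-2-enoate | C/C(I)=C/C(=O)OC
F6 | step 10 | methyl Z-enynoate (methyl ester of 14) | C/C(C#C/C=C(\C)CC[C@@H]1[C@@]2(C)CCC[C@@](C)(CO)[C@@H]2[C@@H](O)C[C@@]1(C)O)=C/C(=O)OC
F7 | step 8 | (13E)-8α-hydroxy-6α,18-bis(triethylsilyloxy)labd-13-en-15-al | O=C/C=C(\C)CC[C@@H]1[C@@]2(C)CCC[C@@](C)(CO[Si](CC)(CC)CC)[C@@H]2[C@@H](O[Si](CC)(CC)CC)C[C@@]1(C)O
F8 | step 8 | 6α,18-bis(triethylsilyl) ether 1,1-dibromodiene | BrC(Br)=C/C=C(\C)CC[C@@H]1[C@@]2(C)CCC[C@@](C)(CO[Si](CC)(CC)CC)[C@@H]2[C@@H](O[Si](CC)(CC)CC)C[C@@]1(C)O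
F9 | step 8 | 6α,18-bis(triethylsilyl) ether of enyne 11 | C#C/C=C(\C)CC[C@@H]1[C@@]2(C)CCC[C@@](C)(CO[Si](CC)(CC)CC)[C@@H]2[C@@H](O[Si](CC)(CC)CC)C[C@@]1(C)O
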